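**Retrosynthetic overview**

- The four benzyl ethers are removed last by hydrogenolysis. Ring C is closed before that by a Baker–Venkataraman acyl shift and cyclodehydration of the C8a benzoate of a C4a α-methoxyacetyl phenol; ring B comes from benzoyl chloride.
- The C4 carbon is placed on C4a by chelation-controlled ortho-formylation of the C8a phenol (C4a is its only free ortho carbon), followed by a one-carbon extension.
- Strategic feature: in ring A (C4a, C5, C6, C7, C8, C8a) the benzylic carbon C8 lies between the oxygenated carbons C7 and C8a. This is the 2-alkyl-3-alkoxy pattern of a cyclobutenone joined to the oxygen-bearing carbon of a siloxyalkyne, so ring A is made by benzannulation (C4a–C5 and C8–C8a formed; O5 free, O7 benzyl, O8a silyl).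
- The cyclobutenone comes from the ring D aldehyde and cyclobutane-1,3-dione (reductive alkylation, O-benzylation). The aldehyde comes from 2-methylphloroglucinol (acylation, para-O-methylation, formylation, benzylation), and the siloxyalkyne from (trimethylsilyl)acetylene.
- Ring order: ring D (bought as the arene, then substituted), ring A (benzannulation), ring C (acyl shift and dehydration).

Key step: step 10

**Remarks on the chemistry**

- ArD stands for 2,4-bis(benzyloxy)-6-methoxy-5-methyl-3-(3-phenylpropanoyl)phenyl, counted from the ring carbon that carries the CH2 (or CHO) group. Flavone numbering is used for rings A and C.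
- The ring A ketone is not introduced by a Lewis-acid acyl migration of a methoxyacetate. Chelating Lewis acids cleave benzyl ethers beside the ring D ketone, and alkoxyacetyl cations lose CO.
- Step 10 is a one-to-one addition of 11 and 16 in which all atoms of both partners end in 21; the alkyne is simply charged in excess.
- All starting materials (2-methylphloroglucinol, 3-phenylpropanoyl chloride, 3-ethoxycyclobut-2-en-1-one, (trimethylsilyl)acetylene, benzoyl chloride) are assumed to be purchased.

**Route**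

Step 1
Reactants: 1 2-methylphloroglucinol; 2 3-phenylpropanoyl chloride
Product: 3 1-(2,4,6-trihydroxy-3-methylphenyl)-3-phenylpropan-1-one
Conditions: AlCl3 (4 equiv), CH2Cl2–PhNO2, 0 °C to 50 °C; then 1 M HCl
Reagents that add atoms: none
Why: Friedel–Crafts C-acylation of the phloroglucinol nucleus, whose two free ring carbons are equivalent, so a single monoketone should form and the first acyl group deactivates the ring against a second.

Step 2
Reactants: 3 1-(2,4,6-trihydroxy-3-methylphenyl)-3-phenylpropan-1-one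
Product: 4 1-(2,6-dihydroxy-4-methoxy-3-methylphenyl)-3-phenylpropan-1-one
Conditions: Me2SO4 (1.0 equiv), K2CO3 (1.0 equiv), acetone, rt
Reagents that add atoms: dimethyl sulfate COS(=O)(=O)OC
Why: Selective Williamson O-methylation, since the hydroxyl para to the ketone is the most acidic and is not hydrogen-bonded to the carbonyl, so one equivalent of reagent should methylate it in preference to the two chelated ortho hydroxyls.

Step 3
Reactants: 4 1-(2,6-dihydroxy-4-methoxy-3-methylphenyl)-3-phenylpropan-1-one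
Product: 5 2,4-dihydroxy-6-methoxy-5-methyl-3-(3-phenylpropanoyl)benzaldehyde
Conditions: Cl2CHOMe (1.5 equiv), TiCl4 (3 equiv), CH2Cl2, 0 °C; then ice-water
Reagents that add atoms: dichloromethyl methyl ether COC(Cl)Cl; water O
Why: Rieche formylation at the only unsubstituted ring carbon, ortho to a titanium phenoxide; it is placed before benzylation because TiCl4 would cleave benzyl ethers beside the ketone.

Step 4
Reactants: 5 2,4-dihydroxy-6-methoxy-5-methyl-3-(3-phenylpropanoyl)benzaldehyde
Product: 6 2,4-bis(benzyloxy)-6-methoxy-5-methyl-3-(3-phenylpropanoyl)benzaldehyde (ArD–CHO)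
Conditions: BnBr (3 equiv), K2CO3 (4 equiv), Bu4NI (cat.), DMF, 60 °C
Reagents that add atoms: benzyl bromide BrCc1ccccc1
Why: Williamson bis-O-benzylation of the two chelated phenols under forcing carbonate/DMF conditions; the aldehyde has no α-hydrogen and K2CO3 does not enolise the hindered ketone.

Step 5
Reactants: 7 3-ethoxycyclobut-2-en-1-one
Product: 8 cyclobutane-1,3-dione (enol form 3-hydroxycyclobut-2-en-1-one)
Conditions: 1 M aq HCl, 0 °C to rt; used at once
Reagents that add atoms: water O
Why: Acid hydrolysis of the vinylogous ester to the vinylogous acid, the established preparation of this dione.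

Step 6
Reactants: 6 ArD–CHO; 8 cyclobutane-1,3-dione
Product: 10 3-hydroxy-2-(ArD-methyl)cyclobut-2-en-1-one (enol of the 2-substituted cyclobutane-1,3-dione), via arylidene dione 9 (not isolated)
Conditions: Hantzsch ester (1.1 equiv), L-proline (10 mol %), CH2Cl2, rt to 40 °C
Reagents that add atoms: none
Why: Three-component reductive alkylation (Knoevenagel condensation, then conjugate hydride transfer from the Hantzsch ester) as practised on cyclic 1,3-diones; the strongly acidic dione should condense under mild amine catalysis and the strained alkylidene dione 9 should be reduced before it can add a second dione.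

Step 7
Reactants: 10 3-hydroxy-2-(ArD-methyl)cyclobut-2-en-1-one
Product: 11 3-(benzyloxy)-2-(ArD-methyl)cyclobut-2-en-1-one
Conditions: BnBr (1.2 equiv), K2CO3 (1.2 equiv), DMF, 0 °C to rt
Reagents that add atoms: benzyl bromide BrCc1ccccc1
Why: O-Alkylation of a vinylogous carboxylate; deprotonation of the enol gives an anion that is symmetrical about C2, so benzylation on either oxygen should give the same 2-substituted 3-benzyloxy enone, and C-benzylation at the substituted, strained C2 is disfavoured.

Step 8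
Reactants: 12 (trimethylsilyl)acetylene
Product: 15 triisopropyl{[(trimethylsilyl)ethynyl]oxy}silane, via lithium acetylide 13 (not isolated), via lithium ynolate 14 (not isolated)
Conditions: n-BuLi, THF, −78 °C; t-BuOOLi (from t-BuOOH and LiN(SiMe3)2), −78 °C to 0 °C; iPr3SiOTf, −78 °C to rt
Reagents that add atoms: tert-butyl hydroperoxide (as its lithium salt) CC(C)(C)OO; triisopropylsilyl trifluoromethanesulfonate CC(C)[Si](OS(=O)(=O)C(F)(F)F)(C(C)C)C(C)C
Why: Oxidation of a lithium acetylide to the ynolate with lithium tert-butyl peroxide (Julia oxidation) and O-silylation with a bulky silyl triflate, the standard preparation of 1-siloxyalkynes; the C-silyl group keeps the acetylene monolithiated.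

Step 9
Reactants: 15 triisopropyl{[(trimethylsilyl)ethynyl]oxy}silane
Product: 16 (triisopropylsilyloxy)ethyne
Conditions: K2CO3 (0.2 equiv), MeOH, 0 °C, short contact; cold pentane extraction
Reagents that add atoms: none
Why: Base-catalysed methanolysis of the alkynyl C–SiMe3 bond, which should be far faster than attack at the hindered O–Si(iPr)3 group, frees the terminal siloxyalkyne.

Step 10
Reactants: 11 3-(benzyloxy)-2-(ArD-methyl)cyclobut-2-en-1-one; 16 (triisopropylsilyloxy)ethyne
Product: 21 3-(benzyloxy)-4-(ArD-methyl)-5-(triisopropylsilyloxy)phenol, via vinylketene 17 (not isolated), via vinylcyclobutenone 18 (not isolated), via dienylketene 19 (not isolated), via cyclohexadienone 20 (not isolated)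
Conditions: toluene, sealed tube, 80 °C then 110 °C; alkyne charged in excess, cyclobutenone added slowly
Reagents that add atoms: none
Why: Danheiser benzannulation: heat opens 11 by four-electron electrocyclic ring opening to vinylketene 17, which adds 16 in a (2+2) cycloaddition that forms C4a–C5 and C8–C8a and gives 4-vinylcyclobutenone 18. A second four-electron opening gives dienylketene 19, and ring A closes by thermal six-electron (disrotatory) electrocyclization of 19 between C5 and C6, after which cyclohexadienone 20 tautomerizes to phenol 21. The closest known reactions are the annulations of cyclobutenones with 1-siloxyalkynes, which give monosilylated resorcinols, and with terminal alkoxyacetylenes, which give resorcinol monoethers. No stereocentre survives, because the quaternary carbon of racemic 18 becomes aromatic C8. The step needs the regiochemistry of the (2+2) addition, and this is secured by the polarity of the partners: the unsubstituted, nucleophilic alkyne carbon bonds to the electrophilic ketene carbonyl carbon, so the silyloxy carbon becomes C8a next to benzyl-bearing C8. The ketene oxygen becomes the free 5-hydroxyl and the benzyloxy group of 11 ends on C7, so the three oxygens of ring A leave the step as OH, OBn and OSi(iPr)3 and every atom of both partners is kept in 21.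

Step 11
Reactants: 21 3-(benzyloxy)-4-(ArD-methyl)-5-(triisopropylsilyloxy)phenol
Product: 22 [3,5-bis(benzyloxy)-2-(ArD-methyl)phenoxy]triisopropylsilane
Conditions: BnBr (1.3 equiv), K2CO3 (2 equiv), acetone, 50 °C
Reagents that add atoms: benzyl bromide BrCc1ccccc1
Why: Williamson O-benzylation of the unhindered free phenol (O5) under conditions that leave the aryl triisopropylsilyl ether untouched.

Step 12
Reactants: 22 [3,5-bis(benzyloxy)-2-(ArD-methyl)phenoxy]triisopropylsilane
Product: 23 3,5-bis(benzyloxy)-2-(ArD-methyl)phenol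
Conditions: Bu4NF (1.1 equiv), AcOH (1.1 equiv), THF, 0 °C
Reagents that add atoms: none
Why: Fluoride-induced cleavage of the aryl silyl ether frees only the oxygen next to the benzylic carbon (O8a), which is the oxygen that must later close ring C.

Step 13
Reactants: 23 3,5-bis(benzyloxy)-2-(ArD-methyl)phenol
Product: 24 4,6-bis(benzyloxy)-2-hydroxy-3-(ArD-methyl)benzaldehyde
Conditions: MgCl2 (2 equiv), Et3N (4 equiv), (CH2O)n (6 equiv), THF, reflux; then 1 M HCl
Reagents that add atoms: paraformaldehyde (formaldehyde) C=O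
Why: Magnesium-mediated ortho-formylation (Casnati–Skattebøl type): the magnesium phenoxide delivers formaldehyde only to a carbon ortho to the free hydroxyl, C4a is the one such carbon that bears hydrogen, and no strong Lewis acid touches the benzyl ethers beside the ring D ketone.

Step 14
Reactants: 24 4,6-bis(benzyloxy)-2-hydroxy-3-(ArD-methyl)benzaldehyde
Product: 25 1-[4,6-bis(benzyloxy)-2-hydroxy-3-(ArD-methyl)phenyl]-2-methoxyethan-1-ol (racemic)
Conditions: MeOCH2MgCl (3 equiv, from MeOCH2Cl and Mg, THF, −25 °C), THF, −25 °C to 0 °C; sat. aq NH4Cl; crude product carried on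
Reagents that add atoms: (methoxymethyl)magnesium chloride COC[Mg]Cl
Why: Grignard addition to the magnesium-chelated salicylaldehyde, which is far more electrophilic than the di-ortho-substituted ring D ketone; the new carbinol centre forms racemic and is erased in step 15.

Step 15
Reactants: 25 1-[4,6-bis(benzyloxy)-2-hydroxy-3-(ArD-methyl)phenyl]-2-methoxyethan-1-ol
Product: 26 1-[4,6-bis(benzyloxy)-2-hydroxy-3-(ArD-methyl)phenyl]-2-methoxyethan-1-one
Conditions: activated MnO2 (20 equiv), CH2Cl2, rt
Reagents that add atoms: none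
Why: MnO2 oxidation of an electron-rich benzylic alcohol to the hydrogen-bonded ortho-hydroxyaryl ketone under neutral conditions that spare benzyl ethers and the diarylmethane CH2.

Step 16
Reactants: 26 1-[4,6-bis(benzyloxy)-2-hydroxy-3-(ArD-methyl)phenyl]-2-methoxyethan-1-one; 27 benzoyl chloride
Product: 28 3,5-bis(benzyloxy)-2-(methoxyacetyl)-6-(ArD-methyl)phenyl benzoate
Conditions: Et3N (2 equiv), DMAP (0.1 equiv), CH2Cl2, 0 °C to rt
Reagents that add atoms: none
Why: DMAP-catalysed O-acylation of the only free hydroxyl (O8a) places the benzoyl group (C2 and ring B) on the oxygen that becomes O1.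

Step 17
Reactants: 28 3,5-bis(benzyloxy)-2-(methoxyacetyl)-6-(ArD-methyl)phenyl benzoate
Product: 30 5,7-bis(benzyloxy)-3-methoxy-2-phenyl-8-(ArD-methyl)-4H-chromen-4-one, via diketone 29 (not isolated)
Conditions: LiN(SiMe3)2 (3.5 equiv), THF, −78 °C to 0 °C; AcOH quench; then p-TsOH·H2O (0.2 equiv), toluene, 70 °C
Reagents that add atoms: none
Why: Baker–Venkataraman rearrangement (intramolecular Claisen transfer of the benzoyl group to the α-methoxy enolate through a six-membered transition state) followed by acid cyclodehydration of diketone 29; with O5 benzylated only O8a can close ring C, which fixes the 8-benzyl flavone.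

Step 18
Reactants: 30 5,7-bis(benzyloxy)-3-methoxy-2-phenyl-8-(ArD-methyl)-4H-chromen-4-one
Product: 31 8-{[2,4-dihydroxy-6-methoxy-5-methyl-3-(3-phenylpropanoyl)phenyl]methyl}-5,7-dihydroxy-3-methoxy-2-phenyl-4H-chromen-4-one (CNP0280022.0)
Conditions: H2 (1 atm), Pd/C (10 wt % Pd), EtOAc–MeOH, rt
Reagents that add atoms: none
Why: Catalytic hydrogenolysis of the four aryl benzyl ethers under neutral conditions, which should leave the two methyl ethers, the tetrasubstituted C2=C3 bond and the hindered aryl ketone intact.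

**Compound list**

1 | 2-methylphloroglucinol | Cc1c(O)cc(O)cc1O | starting material
2 | 3-phenylpropanoyl chloride | O=C(Cl)CCc1ccccc1 | starting material
3 | 1-(2,4,6-trihydroxy-3-methylphenyl)-3-phenylpropan-1-one | Cc1c(O)cc(O)c(C(=O)CCc2ccccc2)c1O | intermediate
4 | 1-(2,6-dihydroxy-4-methoxy-3-methylphenyl)-3-phenylpropan-1-one | COc1cc(O)c(C(=O)CCc2ccccc2)c(O)c1C | intermediate
5 | 2,4-dihydroxy-6-methoxy-5-methyl-3-(3-phenylpropanoyl)benzaldehyde | O=Cc1c(O)c(C(=O)CCc2ccccc2)c(O)c(C)c1OC | intermediate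
6 | 2,4-bis(benzyloxy)-6-methoxy-5-methyl-3-(3-phenylpropanoyl)benzaldehyde (ArD–CHO) | O=Cc1c(OCc2ccccc2)c(C(=O)CCc2ccccc2)c(OCc2ccccc2)c(C)c1OC | intermediate
7 | 3-ethoxycyclobut-2-en-1-one | CCOC1=CC(=O)C1 | starting material
8 | cyclobutane-1,3-dione | O=C1CC(=O)C1 | intermediate
9 | 2-(ArD-methylidene)cyclobutane-1,3-dione | O=C1CC(=O)C1=Cc1c(OCc2ccccc2)c(C(=O)CCc2ccccc2)c(OCc2ccccc2)c(C)c1OC | intermediate (not isolated)
10 | 3-hydroxy-2-(ArD-methyl)cyclobut-2-en-1-one | O=C1CC(O)=C1Cc1c(OC)c(C)c(OCc2ccccc2)c(C(=O)CCc2ccccc2)c1OCc1ccccc1 | intermediate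
11 | 3-(benzyloxy)-2-(ArD-methyl)cyclobut-2-en-1-one | O=C1CC(OCc2ccccc2)=C1Cc1c(OC)c(C)c(OCc2ccccc2)c(C(=O)CCc2ccccc2)c1OCc1ccccc1 | intermediate (key-step precursor)
12 | (trimethylsilyl)acetylene | C#C[Si](C)(C)C | starting material
13 | lithium (trimethylsilyl)acetylide | [Li]C#C[Si](C)(C)C | intermediate (not isolated)
14 | lithium 2-(trimethylsilyl)ethynolate | [Li+].[O-]C#C[Si](C)(C)C | intermediate (not isolated)
15 | triisopropyl{[(trimethylsilyl)ethynyl]oxy}silane | CC(C)[Si](OC#C[Si](C)(C)C)(C(C)C)C(C)C | intermediate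
16 | (triisopropylsilyloxy)ethyne | C#CO[Si](C(C)C)(C(C)C)C(C)C | intermediate (key-step precursor)
17 | 2-(ArD-methyl)-3-(benzyloxy)buta-1,3-dien-1-one (vinylketene) | O=C=C(Cc1c(OC)c(C)c(OCc2ccccc2)c(C(=O)CCc2ccccc2)c1OCc1ccccc1)C(=C)OCc1ccccc1 | intermediate (not isolated)
18 | 4-(ArD-methyl)-4-[1-(benzyloxy)ethenyl]-3-(triisopropylsilyloxy)cyclobut-2-en-1-one (racemic) | O=C1C=C(O[Si](C(C)C)(C(C)C)C(C)C)C1(Cc1c(OC)c(C)c(OCc2ccccc2)c(C(=O)CCc2ccccc2)c1OCc1ccccc1)C(=C)OCc1ccccc1 | intermediate (not isolated)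
19 | (3E)-4-(ArD-methyl)-5-(benzyloxy)-3-(triisopropylsilyloxy)hexa-1,3,5-trien-1-one (dienylketene) | O=C=C/C(O[Si](C(C)C)(C(C)C)C(C)C)=C(/Cc1c(OC)c(C)c(OCc2ccccc2)c(C(=O)CCc2ccccc2)c1OCc1ccccc1)C(=C)OCc1ccccc1 | intermediate (not isolated)
20 | 5-(benzyloxy)-4-(ArD-methyl)-3-(triisopropylsilyloxy)cyclohexa-2,4-dien-1-one | O=C1C=C(O[Si](C(C)C)(C(C)C)C(C)C)C(Cc2c(OC)c(C)c(OCc3ccccc3)c(C(=O)CCc3ccccc3)c2OCc2ccccc2)=C(OCc2ccccc2)C1 | intermediate (not isolated)
21 | 3-(benzyloxy)-4-(ArD-methyl)-5-(triisopropylsilyloxy)phenol | Oc1cc(O[Si](C(C)C)(C(C)C)C(C)C)c(Cc2c(OC)c(C)c(OCc3ccccc3)c(C(=O)CCc3ccccc3)c2OCc2ccccc2)c(OCc2ccccc2)c1 | intermediate (key-step product)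
22 | [3,5-bis(benzyloxy)-2-(ArD-methyl)phenoxy]triisopropylsilane | CC(C)[Si](Oc1cc(OCc2ccccc2)cc(OCc2ccccc2)c1Cc1c(OC)c(C)c(OCc2ccccc2)c(C(=O)CCc2ccccc2)c1OCc1ccccc1)(C(C)C)C(C)C | intermediate
23 | 3,5-bis(benzyloxy)-2-(ArD-methyl)phenol | Oc1cc(OCc2ccccc2)cc(OCc2ccccc2)c1Cc1c(OC)c(C)c(OCc2ccccc2)c(C(=O)CCc2ccccc2)c1OCc1ccccc1 | intermediate
24 | 4,6-bis(benzyloxy)-2-hydroxy-3-(ArD-methyl)benzaldehyde | O=Cc1c(O)c(Cc2c(OC)c(C)c(OCc3ccccc3)c(C(=O)CCc3ccccc3)c2OCc2ccccc2)c(OCc2ccccc2)cc1OCc1ccccc1 | intermediate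
25 | 1-[4,6-bis(benzyloxy)-2-hydroxy-3-(ArD-methyl)phenyl]-2-methoxyethan-1-ol (racemic) | COCC(O)c1c(O)c(Cc2c(OC)c(C)c(OCc3ccccc3)c(C(=O)CCc3ccccc3)c2OCc2ccccc2)c(OCc2ccccc2)cc1OCc1ccccc1 | intermediate
26 | 1-[4,6-bis(benzyloxy)-2-hydroxy-3-(ArD-methyl)phenyl]-2-methoxyethan-1-one | COCC(=O)c1c(O)c(Cc2c(OC)c(C)c(OCc3ccccc3)c(C(=O)CCc3ccccc3)c2OCc2ccccc2)c(OCc2ccccc2)cc1OCc1ccccc1 | intermediate
27 | benzoyl chloride | O=C(Cl)c1ccccc1 | starting material
28 | 3,5-bis(benzyloxy)-2-(methoxyacetyl)-6-(ArD-methyl)phenyl benzoate | COCC(=O)c1c(OC(=O)c2ccccc2)c(Cc2c(OC)c(C)c(OCc3ccccc3)c(C(=O)CCc3ccccc3)c2OCc2ccccc2)c(OCc2ccccc2)cc1OCc1ccccc1 | intermediate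
29 | 1-[4,6-bis(benzyloxy)-2-hydroxy-3-(ArD-methyl)phenyl]-2-methoxy-3-phenylpropane-1,3-dione | COC(C(=O)c1ccccc1)C(=O)c1c(O)c(Cc2c(OC)c(C)c(OCc3ccccc3)c(C(=O)CCc3ccccc3)c2OCc2ccccc2)c(OCc2ccccc2)cc1OCc1ccccc1 | intermediate (not isolated)
30 | 5,7-bis(benzyloxy)-3-methoxy-2-phenyl-8-(ArD-methyl)-4H-chromen-4-one | COc1c(-c2ccccc2)oc2c(Cc3c(OC)c(C)c(OCc4ccccc4)c(C(=O)CCc4ccccc4)c3OCc3ccccc3)c(OCc3ccccc3)cc(OCc3ccccc3)c2c1=O | intermediate
31 | 8-{[2,4-dihydroxy-6-methoxy-5-methyl-3-(3-phenylpropanoyl)phenyl]methyl}-5,7-dihydroxy-3-methoxy-2-phenyl-4H-chromen-4-one | COc1c(C)c(O)c(C(=O)CCc2ccccc2)c(O)c1Cc1c(O)cc(O)c2c(=O)c(OC)c(-c3ccccc3)oc12 | target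

**Step count**

Total: 18 steps. Longest linear sequence: 15 steps (steps 1–4, 6, 7, 10–18).

**Three steps most likely to fail**

1. Step 10 (benzannulation).
   - What may go wrong: the donor-stabilised 3-alkoxycyclobutenone may open too slowly. The terminal siloxyalkyne may isomerise by 1,3-silyl shift to a silylketene before it is captured, which is why it is charged in excess. The vinylketene may dimerise.
   - Fallback, setting out from 6 and coming back at 23: aldehyde 6 is reduced with NaBH4 (MeOH–THF, 0 °C; the hindered ketone is spared) to 1-[2,6-bis(benzyloxy)-3-(hydroxymethyl)-4-methoxy-5-methylphenyl]-3-phenylpropan-1-one F1. F1 then alkylates purchased 3,5-bis(benzyloxy)phenol in a Friedel–Crafts benzylation (H2SO4 on silica gel, CH2Cl2, rt). Attack should occur at C2 of that phenol, ortho to the hydroxyl, in preference to the more hindered C4 between the two benzyloxy groups. This should give 23, and the route continues at step 13.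

2. Step 6 (reductive alkylation of cyclobutane-1,3-dione).
   - What may go wrong: the Knoevenagel condensation of the di-ortho-substituted aldehyde may be sluggish. The catalyst may be tied up as a vinylogous amide. The four-membered dione may be cleaved or may add twice.
   - Fallback, setting out from 6 and coming back at 10: reductive alkylation of Meldrum's acid with 6 (Hantzsch ester, L-proline, EtOH) should give 5-(ArD-methyl)-2,2-dimethyl-1,3-dioxane-4,6-dione F2. Heating in aqueous pyridine (hydrolysis and decarboxylation) should give 3-(ArD)propanoic acid F3. 1-Chloro-N,N,2-trimethylprop-1-en-1-amine converts it into 3-(ArD)propanoyl chloride F4. Et3N in the presence of purchased ethoxyacetylene generates the ketene 3-(ArD)prop-1-en-1-one F5, which adds the alkoxyalkyne in a (2+2) cycloaddition to give 3-ethoxy-4-(ArD-methyl)cyclobut-2-en-1-one F6. Cold aqueous HCl hydrolyses the enol ether of F6 to 10.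

3. Step 14 (one-carbon extension with MeOCH2MgCl).
   - What may go wrong: the carbenoid-like Grignard reagent decomposes above about −20 °C. Addition to the chelated phenoxide aldehyde may stay incomplete. The electron-rich ortho-hydroxybenzylic alcohol may ionise during work-up.
   - Fallback, setting out from 24 and coming back at 29: phenol 24 is protected (MeOCH2Cl, iPr2NEt, CH2Cl2) as 4,6-bis(benzyloxy)-2-(methoxymethoxy)-3-(ArD-methyl)benzaldehyde F7. The lithium enolate of purchased 2-methoxy-1-phenylethan-1-one (LiN(iPr)2, THF, −78 °C) adds to F7 in an aldol addition to give 3-[4,6-bis(benzyloxy)-2-(methoxymethoxy)-3-(ArD-methyl)phenyl]-3-hydroxy-2-methoxy-1-phenylpropan-1-one F8 as a mixture of diastereomers. Dess–Martin periodinane oxidises F8 to 1-[4,6-bis(benzyloxy)-2-(methoxymethoxy)-3-(ArD-methyl)phenyl]-2-methoxy-3-phenylpropane-1,3-dione F9. HCl in MeOH removes the acetal to give 29, which is cyclised under the acid conditions of step 17 to 30. This brings C3, C2 and ring B in one piece and needs neither the Grignard reagent nor the free benzylic alcohol.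

**Further compounds**

F1 | step 10 | 1-[2,6-bis(benzyloxy)-3-(hydroxymethyl)-4-methoxy-5-methylphenyl]-3-phenylpropan-1-one | OCc1c(OC)c(C)c(OCc2ccccc2)c(C(=O)CCc2ccccc2)c1OCc1ccccc1
F2 | step 6 | 5-(ArD-methyl)-2,2-dimethyl-1,3-dioxane-4,6-dione | CC1(C)OC(=O)C(Cc2c(OC)c(C)c(OCc3ccccc3)c(C(=O)CCc3ccccc3)c2OCc2ccccc2)C(=O)O1
F3 | step 6 | 3-(ArD)propanoic acid | OC(=O)CCc1c(OC)c(C)c(OCc2ccccc2)c(C(=O)CCc2ccccc2)c1OCc1ccccc1
F4 | step 6 | 3-(ArD)propanoyl chloride | ClC(=O)CCc1c(OC)c(C)c(OCc2ccccc2)c(C(=O)CCc2ccccc2)c1OCc1ccccc1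
F5 | step 6 | 3-(ArD)prop-1-en-1-one (ketene) | O=C=CCc1c(OC)c(C)c(OCc2ccccc2)c(C(=O)CCc2ccccc2)c1OCc1ccccc1
F6 | step 6 | 3-ethoxy-4-(ArD-methyl)cyclobut-2-en-1-one (racemic) | CCOC1=CC(=O)C1Cc1c(OC)c(C)c(OCc2ccccc2)c(C(=O)CCc2ccccc2)c1OCc1ccccc1
F7 | step 14 | 4,6-bis(benzyloxy)-2-(methoxymethoxy)-3-(ArD-methyl)benzaldehyde | O=Cc1c(OCOC)c(Cc2c(OC)c(C)c(OCc3ccccc3)c(C(=O)CCc3ccccc3)c2OCc2ccccc2)c(OCc2ccccc2)cc1OCc1ccccc1
F8 | step 14 | 3-[4,6-bis(benzyloxy)-2-(methoxymethoxy)-3-(ArD-methyl)phenyl]-3-hydroxy-2-methoxy-1-phenylpropan-1-one (mixture of diastereomers) | COC(C(=O)c1ccccc1)C(O)c1c(OCOC)c(Cc2c(OC)c(C)c(OCc3ccccc3)c(C(=O)CCc3ccccc3)c2OCc2ccccc2)c(OCc2ccccc2)cc1OCc1ccccc1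
F9 | step 14 | 1-[4,6-bis(benzyloxy)-2-(methoxymethoxy)-3-(ArD-methyl)phenyl]-2-methoxy-3-phenylpropane-1,3-dione | COC(C(=O)c1ccccc1)C(=O)c1c(OCOC)c(Cc2c(OC)c(C)c(OCc3ccccc3)c(C(=O)CCc3ccccc3)c2OCc2ccccc2)c(OCc2ccccc2)cc1OCc1ccccc1
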